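Numbering used throughout: tetralin carbons C1–C8a with C1 carrying the side chain, C4 the methyl group, C5/C6 the hydroxyl groups and C7 the carboxyl group. In the side chain C11 is bonded to C1, C12–C14 are methylenes, and C15 carries the methyl group. Ring A is the saturated ring, ring B the arene.

Assumption: in step 5 the (R)-configured phosphoramidite–alkene ligand is taken to be the enantiomer that opens the Re face of the aryl-bearing allyl terminus to the nucleophile (giving (S) at C1); if its sense is the opposite, the (S)-ligand is used and nothing else changes.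

## Analysis of the target

The target 21 is a tetralin in which a saturated ring A (C1–C4, C4a, C8a) is fused to an arene ring B. Ring B carries hydroxyl groups on C5 and C6 and a carboxyl group on C7, and only C8 is unsubstituted. C1 bears a seven-carbon chain with hydroxymethyl groups on C11 and C15, and C4 bears a methyl group. There are four stereocentres: C1 (S) and C4 (R) are trans across ring A, C11 (S) is bonded directly to C1, and C15 (S) is separated from the rest by three methylene groups. When HOCH2–C11–C1–C2 is drawn as a zigzag, the C12 branch on C11 and the aryl group on C1 lie on opposite sides. This anti relationship is what an enamine Michael addition, the obvious acyclic method, does not deliver. Sensitive features are the 2,3-dihydroxybenzoic acid unit (air oxidation, decarboxylation on strong heating) and two primary alcohols that must be kept apart from the other oxygen functions. The difficulty lies in the contiguous C1/C11 pair, the remote 1,4-trans relationship in a ring without other handles, and the crowded arene. The plan rests on the fact that C4 carries only a methyl group and the arene carbon C4a: C4 with its methyl group is an acetyl group on C4a, C3 is an aldehyde two carbons from C1, and reductive union of these two carbonyl carbons makes C3=C4 and closes ring A.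

## Retrosynthetic reasoning

**21 ⇐ 20.** The two aryl O–methyl bonds are cut last. Methyl ethers are the catechol protection that survives organolithium, hydroboration and low-valent titanium chemistry, and the C6 methoxy group also serves as the director for C7. The forward step is a Lewis-acid ether cleavage that must leave the carboxyl group and the two primary alcohols intact.

**20 ⇐ 18 (through 19).** The C7–carboxyl bond is cut because C7 is the only ring position that carries hydrogen ortho to a methoxy group. Directed ortho-metalation to the aryllithium 19 and carboxylation therefore need no halogen, and the arene can be bought without the carboxyl group. The forward reaction has to lithiate C7 in the presence of two alkoxides.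

**18 ⇐ 17.** The C3–H and C4–H bonds come from hydrogenation of the C3=C4 alkene. The C1 side chain prefers the pseudoaxial position (peri hydrogen on C8) and covers one face of the alkene, so an undirected catalyst would add from the other face and give the cis isomer. With the C11 hydroxymethyl group free, the same substituent becomes the control element: a cationic iridium catalyst bound to that hydroxyl group delivers hydrogen to its own face and places the C4 methyl group trans.

**17 ⇐ 16.** The two O–Si bonds are cut here. The silyl ethers are needed up to ring closure and are removed just before the hydroxyl group is needed as a director.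

**16 ⇐ 15.** The C3=C4 double bond is cut into an aldehyde (C3) and an aryl methyl ketone (C4). This is the one place in ring A where both carbons can be carbonyl carbons and where no stereocentre is at stake. The alternative cuts at C1–C8a or C4–C4a would need benzylic cations or aryl organometallics next to stereocentres. The forward reaction is a reductive carbonyl coupling that must favour ring closure over dimerisation.

**15 ⇐ 14 ⇐ 12 (through 13).** C3 is taken back to the alcohol oxidation level, and the C4a–C4 bond to a C4a–Br bond that is coupled with an acetyl anion equivalent (enol ether 13, then hydrolysis). The bromine marks C4a from the first compound on. Electrophilic acylation of such an arene would go para to a methoxy group and never between the C5 oxygen and the ring-fusion carbon.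

**12 ⇐ 10 (through 11) ⇐ 9.** The C3–O bond comes from anti-Markovnikov hydroboration of a vinyl group on C1 (alkylborane 11). Silylation of 9 keeps the two primary alcohols distinguishable.

**9 ⇐ 8 ⇐ 5 + 7.** The C1–C11 bond is the stereochemical centre of the plan. It joins the α-carbon of aldehyde 5 to the benzylic carbon of the aryl vinyl carbinol 7. An enamine conjugate addition of 5 to a Michael acceptor made from 6 would form the same bond but gives the syn diastereomer. An iridium/amine dual-catalytic allylation sets C1 and C11 by two independent catalysts and reaches the anti isomer directly, with the vinyl group supplying C2 and C3.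

**7 ⇐ 6.** The C1–C2 bond comes from addition of a vinyl nucleophile to the commercial aldehyde 6.

**5 ⇐ 3 (through 4) ⇐ 2 ⇐ 1.** The aldehyde carbon comes from ozonolysis of a terminal alkene (ozonide 4). The C13–C14 bond comes from coupling the bromide 2 with a five-carbon alkenyl nucleophile. C15 is bought in 1.

## Alternatives that were turned down

**Alternative 1:** The cut is at the two aryl–alkyl bonds C4–C4a and C1–C8a, both traced back to allylic ethers on the catechol oxygens.
- Forward key step: on heating, the allyl unit on O5 would move in one [3,3] shift to the free ortho carbon C4a. The unit on O6, whose ortho carbons are both occupied, would reach the para carbon C8a by an ortho shift followed by a Cope shift. The catechol is released and the product is A1.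
- For: no metal is needed, the C7 ester is present from the start, and no late demethylation or carboxylation is required. On these points it is stronger than the chosen plan.
- Against: A1 still has no ring A, so metathesis and hydrogenation must follow. The O6 ether would have to be a secondary allylic ether carrying the whole C11–C15 chain with defined configuration, which is hard to attach to a hindered catechol oxygen without allylic transposition or elimination. The C1 configuration would have to survive two consecutive sigmatropic shifts through a dienone that has other exits. The second group would enter a position flanked by the first.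
- Comparison: the chosen plan offers a ring closure that is the key step itself, and a C1/C11 pair fixed in one catalytic step.

**Alternative 2:** The cut is inside ring B, at C4a–C8a and C5–C6; the arene is built from a furan and a tethered ynal.
- Forward key step: an intramolecular Diels–Alder reaction on heating, in which the furan termini add across the alkyne. Ring A closes together with an oxygen-bridged ring that opens and aromatises to the C6 phenol, giving A2.
- For: two rings in one step, with the C7 ester and the C6 oxygen placed by the cycloaddition. C4 would be set before ring formation rather than by a late hydrogenation. On these points it is stronger.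
- Against: A2 carries a formyl group on C5 that must still be exchanged for a hydroxyl group. All four stereocentres, including a propargylic C4 and a furfuryl C1 next to C11, must be built into a long acyclic tether by separate asymmetric steps. The ynal and the furan are fragile towards nucleophiles and acid.
- Comparison: the chosen plan buys the arene with its oxygen pattern, reaches the cyclisation substrate 15 in few steps from 5 and 6, and needs no oxidation-state correction on ring B.

**Alternative 3:** The cut is at C1–C8a.
- Forward key step: a chiral iridium–phosphoramidite catalyst would ionise an allylic carbonate, and the para carbon C8a of the C6 phenoxide would attack the inner allyl carbon. This closes ring A and leaves a vinyl group on C1 in A3.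
- For: the ring closure is itself enantioselective, it sets C1 relative to an existing C4 so the trans relationship is fixed at cyclisation, and the two phenolic oxygens come out differentiated. On these points it is stronger than the chosen plan, which needs a separate hydrogenation for C4.
- Against: A3 has no side chain. C11, with two carbon branches, would have to be built from the vinyl group next to C1 by acyclic induction, for which no dependable method exists. The C7 carboxylation and the demethylation are still required.
- Comparison: the chosen plan carries the complete side chain, with C11 and C15 already correct, through the ring closure.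

Key step: step 10

## Route

Step 1
Reactants: 1 (R)-3-bromo-2-methylpropan-1-ol
Product: 2 (R)-(3-bromo-2-methylpropoxy)(tert-butyl)dimethylsilane
Conditions: TBSCl, imidazole, CH2Cl2, 0 °C → rt
Reagents that add atoms: tert-butyldimethylsilyl chloride (TBSCl), CC(C)(C)[Si](C)(C)Cl
Why: Standard silylation of a primary alcohol; the bromide and the stereocentre are not touched.

Step 2
Reactants: 2 (R)-(3-bromo-2-methylpropoxy)(tert-butyl)dimethylsilane
Product: 3 (S)-tert-butyldimethyl[(2-methyloct-7-en-1-yl)oxy]silane
Conditions: CH2=CH(CH2)3MgBr, Li2CuCl4 (5 mol%), THF, −20 °C → rt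
Reagents that add atoms: pent-4-enylmagnesium bromide, C=CCCC[Mg]Br
Why: Copper-catalysed cross-coupling of a primary alkyl bromide with an alkyl Grignard reagent forms C13–C14. The reacting carbon is one removed from C15, whose configuration is kept (the descriptor changes only because the substituent ranking changes).

Step 3
Reactants: 3 (S)-tert-butyldimethyl[(2-methyloct-7-en-1-yl)oxy]silane
Product: 5 (S)-7-[(tert-butyldimethylsilyl)oxy]-6-methylheptanal, via ozonide 4 (not isolated)
Conditions: O3, CH2Cl2, −78 °C; then PPh3, −78 °C → rt
Reagents that add atoms: ozone, [O-][O+]=O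
Why: Ozonolysis with reductive work-up cuts the terminal alkene to the aldehyde; the silyl ether and the remote stereocentre are inert.

Step 4
Reactants: 6 2-bromo-3,4-dimethoxybenzaldehyde
Product: 7 rac-1-(2-bromo-3,4-dimethoxyphenyl)prop-2-en-1-ol
Conditions: CH2=CHMgBr, THF, −78 → 0 °C; then sat. aq. NH4Cl
Reagents that add atoms: vinylmagnesium bromide, C=C[Mg]Br
Why: 1,2-Addition of a vinyl Grignard reagent to the aryl aldehyde. The racemate is sufficient because the next step ionises the carbinol carbon.

Step 5
Reactants: 5 (S)-7-[(tert-butyldimethylsilyl)oxy]-6-methylheptanal; 7 rac-1-(2-bromo-3,4-dimethoxyphenyl)prop-2-en-1-ol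
Product: 9 (2S,3S)-3-(2-bromo-3,4-dimethoxyphenyl)-2-[(4S)-5-[(tert-butyldimethylsilyl)oxy]-4-methylpentyl]pent-4-en-1-ol, via pentenal 8 (not isolated)
Conditions: [Ir(cod)Cl]2 (3 mol%), (R)-BINOL-derived N-(dibenzo[b,f]azepin-5-yl)phosphoramidite (12 mol%), (R)-2-{bis[3,5-bis(trifluoromethyl)phenyl][(trimethylsilyl)oxy]methyl}pyrrolidine (15 mol%), (MeO)2P(O)OH (promoter), ClCH2CH2Cl, 25 °C; then NaBH4, MeOH, 0 °C
Reagents that add atoms: none
Why: Dual iridium/amine catalysis for the α-allylation of a linear aldehyde with a racemic aryl vinyl carbinol: acid-promoted ionisation of 7 gives an allyl–iridium electrophile that is attacked at its aryl-bearing terminus (branched product) with the phosphoramidite–alkene ligand fixing C1, while the (R)-prolinol silyl ether enamine of 5 exposes one face of C11 and should fix it as (S). Because the two catalysts act independently, the (1S,11S) isomer, with the C12 chain and the aryl group anti along the zigzag O=CH–C11–C1–CH=CH2, is reached by the choice of catalyst enantiomers and not by substrate bias, which in an enamine Michael addition would favour the syn isomer. NaBH4 added to the same flask removes the epimerisable α-branched aldehyde 8 before isolation.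

Step 6
Reactants: 9 (2S,3S)-3-(2-bromo-3,4-dimethoxyphenyl)-2-[(4S)-5-[(tert-butyldimethylsilyl)oxy]-4-methylpentyl]pent-4-en-1-ol
Product: 10 tert-butyl{[(2S,3S)-3-(2-bromo-3,4-dimethoxyphenyl)-2-[(4S)-5-[(tert-butyldimethylsilyl)oxy]-4-methylpentyl]pent-4-en-1-yl]oxy}dimethylsilane
Conditions: TBSCl, imidazole, DMF, rt
Reagents that add atoms: tert-butyldimethylsilyl chloride (TBSCl), CC(C)(C)[Si](C)(C)Cl
Why: Silylation of the primary alcohol on C11, so that the hydroxyl group made next at C3 is the only free one.

Step 7
Reactants: 10 tert-butyl{[(2S,3S)-3-(2-bromo-3,4-dimethoxyphenyl)-2-[(4S)-5-[(tert-butyldimethylsilyl)oxy]-4-methylpentyl]pent-4-en-1-yl]oxy}dimethylsilane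
Product: 12 (3S,4S,8S)-3-(2-bromo-3,4-dimethoxyphenyl)-9-[(tert-butyldimethylsilyl)oxy]-4-{[(tert-butyldimethylsilyl)oxy]methyl}-8-methylnonan-1-ol, via 9-BBN alkylborane 11 (not isolated)
Conditions: 9-BBN, THF, 0 °C → rt; then NaOH, H2O2, 0 °C → rt
Reagents that add atoms: hydrogen peroxide, OO
Why: Anti-Markovnikov hydroboration–oxidation of the monosubstituted alkene: 9-BBN places boron on the terminal carbon, and oxidation with retention gives C3 at the alcohol level. The aryl bromide and the silyl ethers are unaffected.

Step 8
Reactants: 12 (3S,4S,8S)-3-(2-bromo-3,4-dimethoxyphenyl)-9-[(tert-butyldimethylsilyl)oxy]-4-{[(tert-butyldimethylsilyl)oxy]methyl}-8-methylnonan-1-ol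
Product: 14 (3S,4S,8S)-3-(2-acetyl-3,4-dimethoxyphenyl)-9-[(tert-butyldimethylsilyl)oxy]-4-{[(tert-butyldimethylsilyl)oxy]methyl}-8-methylnonan-1-ol, via ethoxyvinyl arene 13 (not isolated)
Conditions: Pd(PPh3)4 (10 mol%), Bu3Sn–C(OEt)=CH2, toluene, 110 °C; then 0.5 M HCl, THF, 0 °C, 15 min
Reagents that add atoms: tributyl(1-ethoxyvinyl)stannane, CCOC(=C)[Sn](CCCC)(CCCC)CCCC; water, O
Why: Stille coupling: zerovalent palladium inserts into the C4a–Br bond, the stannane transfers the 1-ethoxyvinyl group, and brief dilute acid hydrolyses the enol ether to the methyl ketone (C4 and its methyl group). The neutral coupling conditions tolerate the free alcohol and both silyl ethers.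

Step 9
Reactants: 14 (3S,4S,8S)-3-(2-acetyl-3,4-dimethoxyphenyl)-9-[(tert-butyldimethylsilyl)oxy]-4-{[(tert-butyldimethylsilyl)oxy]methyl}-8-methylnonan-1-ol
Product: 15 (3S,4S,8S)-3-(2-acetyl-3,4-dimethoxyphenyl)-9-[(tert-butyldimethylsilyl)oxy]-4-{[(tert-butyldimethylsilyl)oxy]methyl}-8-methylnonanal
Conditions: Dess–Martin periodinane, CH2Cl2, 0 °C → rt
Reagents that add atoms: none
Why: Dess–Martin oxidation of the primary alcohol to the aldehyde under nearly neutral conditions. The keto aldehyde should be used at once to forestall aldol condensation.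

Step 10
Reactants: 15 (3S,4S,8S)-3-(2-acetyl-3,4-dimethoxyphenyl)-9-[(tert-butyldimethylsilyl)oxy]-4-{[(tert-butyldimethylsilyl)oxy]methyl}-8-methylnonanal
Product: 16 (1S)-1-[(2S,6S)-1,7-bis[(tert-butyldimethylsilyl)oxy]-6-methylheptan-2-yl]-5,6-dimethoxy-4-methyl-1,2-dihydronaphthalene
Conditions: TiCl3(DME)1.5 (10 equiv), Zn–Cu couple (30 equiv), DME, reflux, 3 h; then 15 added over 30 h by syringe pump, reflux
Reagents that add atoms: none
Why: Intramolecular McMurry coupling: low-valent titanium, made beforehand from TiCl3(DME)1.5 and Zn–Cu couple, transfers one electron to each carbonyl group, the aldehyde and aryl ketone ketyl centres couple to form the C3–C4 bond, and at reflux both C–O bonds are cleaved on the metal to leave the C3=C4 double bond. The closest known reaction type is the cyclisation of keto aldehydes to cycloalkenes with the same reagent. Ring A is closed by direct union of the two former carbonyl carbons in a six-membered ring, four of whose atoms (C1, C8a, C4a, C4) are already held in place by the arene. No stereocentre is formed: C4 becomes an sp2 carbon, C11 is a spectator, and C1 is β to the aldehyde and out of reach of enolisation. The selectivity needed is ring closure over intermolecular coupling of the more reactive aldehyde, which is secured by adding 15 slowly to a large excess of reagent so that its stationary concentration stays low. No benzylic cation arises, so the electron-rich arene is not drawn into side reactions, and aryl methyl ethers and primary silyl ethers should not be reduced.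

Step 11
Reactants: 16 (1S)-1-[(2S,6S)-1,7-bis[(tert-butyldimethylsilyl)oxy]-6-methylheptan-2-yl]-5,6-dimethoxy-4-methyl-1,2-dihydronaphthalene
Product: 17 (2S,6S)-2-[(1S)-5,6-dimethoxy-4-methyl-1,2-dihydronaphthalen-1-yl]-6-methylheptane-1,7-diol
Conditions: TBAF, THF, 0 °C → rt
Reagents that add atoms: none
Why: Fluoride cleavage of both silyl ethers; this frees the C11 hydroxymethyl group that directs the hydrogenation, and the styrene-type alkene is stable to fluoride.

Step 12
Reactants: 17 (2S,6S)-2-[(1S)-5,6-dimethoxy-4-methyl-1,2-dihydronaphthalen-1-yl]-6-methylheptane-1,7-diol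
Product: 18 (2S,6S)-2-[(1S,4R)-5,6-dimethoxy-4-methyl-1,2,3,4-tetrahydronaphthalen-1-yl]-6-methylheptane-1,7-diol
Conditions: [Ir(cod)(PCy3)(py)]PF6 (5 mol%), H2 (1 atm), CH2Cl2, rt
Reagents that add atoms: none
Why: Hydroxyl-directed hydrogenation with a cationic iridium catalyst: the C1 side chain sits pseudoaxial to avoid the peri hydrogen on C8, its C11 hydroxymethyl group binds the metal, and hydrogen is delivered to the face of C3=C4 on the side of that chain. The new hydrogen on C4 is therefore cis to the side chain and the methyl group trans, which is (4R).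

Step 13
Reactants: 18 (2S,6S)-2-[(1S,4R)-5,6-dimethoxy-4-methyl-1,2,3,4-tetrahydronaphthalen-1-yl]-6-methylheptane-1,7-diol
Product: 20 (5R,8S)-8-[(2S,6S)-1,7-dihydroxy-6-methylheptan-2-yl]-3,4-dimethoxy-5-methyl-5,6,7,8-tetrahydronaphthalene-2-carboxylic acid, via C7 aryllithium 19 (not isolated)
Conditions: n-BuLi (4.5 equiv), TMEDA, THF, −78 → 0 °C; then CO2, −78 °C → rt; then 1 M HCl
Reagents that add atoms: carbon dioxide, O=C=O
Why: Directed ortho-metalation: after both alkoxides have formed, n-BuLi/TMEDA removes the C7 hydrogen, the only ring hydrogen ortho to a methoxy group, and CO2 traps the aryllithium. The tertiary benzylic hydrogens on C1 and C4 are kinetically much less acidic, and the alkyl carbonates formed at the alkoxides lose CO2 on acidification.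

Step 14
Reactants: 20 (5R,8S)-8-[(2S,6S)-1,7-dihydroxy-6-methylheptan-2-yl]-3,4-dimethoxy-5-methyl-5,6,7,8-tetrahydronaphthalene-2-carboxylic acid
Product: 21 (5R,8S)-8-[(2S,6S)-1,7-dihydroxy-6-methylheptan-2-yl]-3,4-dihydroxy-5-methyl-5,6,7,8-tetrahydronaphthalene-2-carboxylic acid
Conditions: BBr3 (8 equiv), CH2Cl2, −78 → 0 °C; then H2O, 0 °C, under argon
Reagents that add atoms: none
Why: Lewis-acid cleavage of aryl methyl ethers: boron binds each methoxy oxygen (the C6 one assisted by the neighbouring carboxyl group) and bromide removes the methyl group by SN2. At or below 0 °C the borates of the two primary alcohols should be hydrolysed back to the alcohols on work-up, and no stereocentre is touched.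

## Compound list

1 | (R)-3-bromo-2-methylpropan-1-ol | C[C@H](CO)CBr | starting material
2 | (R)-(3-bromo-2-methylpropoxy)(tert-butyl)dimethylsilane | C[C@H](CO[Si](C)(C)C(C)(C)C)CBr | intermediate
3 | (S)-tert-butyldimethyl[(2-methyloct-7-en-1-yl)oxy]silane | C[C@H](CO[Si](C)(C)C(C)(C)C)CCCCC=C | intermediate
4 | 3-[(5S)-6-[(tert-butyldimethylsilyl)oxy]-5-methylhexyl]-1,2,4-trioxolane (ozonide, both epimers at the ring carbon) | C[C@H](CO[Si](C)(C)C(C)(C)C)CCCCC1OCOO1 | intermediate
5 | (S)-7-[(tert-butyldimethylsilyl)oxy]-6-methylheptanal | C[C@H](CO[Si](C)(C)C(C)(C)C)CCCCC=O | intermediate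
6 | 2-bromo-3,4-dimethoxybenzaldehyde | COc1ccc(C=O)c(Br)c1OC | starting material
7 | rac-1-(2-bromo-3,4-dimethoxyphenyl)prop-2-en-1-ol | C=CC(O)c1ccc(OC)c(OC)c1Br | intermediate
8 | (2S,3S)-3-(2-bromo-3,4-dimethoxyphenyl)-2-[(4S)-5-[(tert-butyldimethylsilyl)oxy]-4-methylpentyl]pent-4-enal | C[C@H](CO[Si](C)(C)C(C)(C)C)CCC[C@H](C=O)[C@H](C=C)c1ccc(OC)c(OC)c1Br | intermediate
9 | (2S,3S)-3-(2-bromo-3,4-dimethoxyphenyl)-2-[(4S)-5-[(tert-butyldimethylsilyl)oxy]-4-methylpentyl]pent-4-en-1-ol | C[C@H](CO[Si](C)(C)C(C)(C)C)CCC[C@H](CO)[C@H](C=C)c1ccc(OC)c(OC)c1Br | intermediate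
10 | tert-butyl{[(2S,3S)-3-(2-bromo-3,4-dimethoxyphenyl)-2-[(4S)-5-[(tert-butyldimethylsilyl)oxy]-4-methylpentyl]pent-4-en-1-yl]oxy}dimethylsilane | C[C@H](CO[Si](C)(C)C(C)(C)C)CCC[C@H](CO[Si](C)(C)C(C)(C)C)[C@H](C=C)c1ccc(OC)c(OC)c1Br | intermediate
11 | 9-[(3S,4S,8S)-3-(2-bromo-3,4-dimethoxyphenyl)-9-[(tert-butyldimethylsilyl)oxy]-4-{[(tert-butyldimethylsilyl)oxy]methyl}-8-methylnonyl]-9-borabicyclo[3.3.1]nonane | C[C@H](CO[Si](C)(C)C(C)(C)C)CCC[C@H](CO[Si](C)(C)C(C)(C)C)[C@H](CCB1C2CCCC1CCC2)c1ccc(OC)c(OC)c1Br | intermediate
12 | (3S,4S,8S)-3-(2-bromo-3,4-dimethoxyphenyl)-9-[(tert-butyldimethylsilyl)oxy]-4-{[(tert-butyldimethylsilyl)oxy]methyl}-8-methylnonan-1-ol | C[C@H](CO[Si](C)(C)C(C)(C)C)CCC[C@H](CO[Si](C)(C)C(C)(C)C)[C@H](CCO)c1ccc(OC)c(OC)c1Br | intermediate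
13 | (3S,4S,8S)-9-[(tert-butyldimethylsilyl)oxy]-4-{[(tert-butyldimethylsilyl)oxy]methyl}-3-[2-(1-ethoxyethenyl)-3,4-dimethoxyphenyl]-8-methylnonan-1-ol | C[C@H](CO[Si](C)(C)C(C)(C)C)CCC[C@H](CO[Si](C)(C)C(C)(C)C)[C@H](CCO)c1ccc(OC)c(OC)c1C(=C)OCC | intermediate
14 | (3S,4S,8S)-3-(2-acetyl-3,4-dimethoxyphenyl)-9-[(tert-butyldimethylsilyl)oxy]-4-{[(tert-butyldimethylsilyl)oxy]methyl}-8-methylnonan-1-ol | C[C@H](CO[Si](C)(C)C(C)(C)C)CCC[C@H](CO[Si](C)(C)C(C)(C)C)[C@H](CCO)c1ccc(OC)c(OC)c1C(C)=O | intermediate
15 | (3S,4S,8S)-3-(2-acetyl-3,4-dimethoxyphenyl)-9-[(tert-butyldimethylsilyl)oxy]-4-{[(tert-butyldimethylsilyl)oxy]methyl}-8-methylnonanal | C[C@H](CO[Si](C)(C)C(C)(C)C)CCC[C@H](CO[Si](C)(C)C(C)(C)C)[C@H](CC=O)c1ccc(OC)c(OC)c1C(C)=O | intermediate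
16 | (1S)-1-[(2S,6S)-1,7-bis[(tert-butyldimethylsilyl)oxy]-6-methylheptan-2-yl]-5,6-dimethoxy-4-methyl-1,2-dihydronaphthalene | C[C@H](CO[Si](C)(C)C(C)(C)C)CCC[C@H](CO[Si](C)(C)C(C)(C)C)[C@@H]1CC=C(C)c2c1ccc(OC)c2OC | intermediate
17 | (2S,6S)-2-[(1S)-5,6-dimethoxy-4-methyl-1,2-dihydronaphthalen-1-yl]-6-methylheptane-1,7-diol | C[C@H](CO)CCC[C@H](CO)[C@@H]1CC=C(C)c2c1ccc(OC)c2OC | intermediate
18 | (2S,6S)-2-[(1S,4R)-5,6-dimethoxy-4-methyl-1,2,3,4-tetrahydronaphthalen-1-yl]-6-methylheptane-1,7-diol | C[C@H](CO)CCC[C@H](CO)[C@@H]1CC[C@@H](C)c2c1ccc(OC)c2OC | intermediate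
19 | C7-lithiated dilithium dialkoxide of 18 | C[C@H](CO[Li])CCC[C@H](CO[Li])[C@@H]1CC[C@@H](C)c2c1cc([Li])c(OC)c2OC | intermediate
20 | (5R,8S)-8-[(2S,6S)-1,7-dihydroxy-6-methylheptan-2-yl]-3,4-dimethoxy-5-methyl-5,6,7,8-tetrahydronaphthalene-2-carboxylic acid | C[C@H](CO)CCC[C@H](CO)[C@@H]1CC[C@@H](C)c2c1cc(C(=O)O)c(OC)c2OC | intermediate
21 | (5R,8S)-8-[(2S,6S)-1,7-dihydroxy-6-methylheptan-2-yl]-3,4-dihydroxy-5-methyl-5,6,7,8-tetrahydronaphthalene-2-carboxylic acid | C[C@H](CO)CCC[C@H](CO)[C@@H]1CC[C@@H](C)c2c1cc(C(=O)O)c(O)c2O | target

## Step count and least certain steps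

Total: 14 steps. Longest linear sequence: 13 steps (steps 1–3 and 5–14); step 4 is the one-step side branch.

**Step 10 (key step).** Intermolecular coupling and oligomerisation may outrun ring closure if the stationary concentration of 15 rises, the reaction may stall before deoxygenation on a poorly active reagent batch, or 15 may undergo Lewis-acid aldol condensation before it is reduced. Fallback, from 15 back to 16: both carbonyl groups would be methylenated with Cp2TiMe2 (toluene, 70 °C) to give the allyl/isopropenyl diene F1. Ring-closing metathesis with the second-generation Grubbs catalyst RuCl2(=CHPh)(H2IMes)(PCy3) in CH2Cl2 at 40 °C would then form C3=C4 with loss of ethene and return to 16.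

**Step 5.** Slow ionisation of the ortho-bromo carbinol may let enamine-mediated epimerisation at C11 erode the C1/C11 relationship, and the acid promoter may partly remove the silyl group. Fallback, from 5 and 6 back to 9, by an Ireland–Claisen rearrangement:
- 5 would be oxidised (NaClO2, NaH2PO4, 2-methylbut-2-ene) to the heptanoic acid F2.
- 6 would be converted by Horner–Wadsworth–Emmons olefination ((EtO)2P(O)CH2CO2Et, NaH) into the ethyl cinnamate F3 and reduced (i-Bu2AlH, −78 °C) to the (E)-cinnamyl alcohol F4.
- Esterification of F2 with F4 (DCC, DMAP) would give the allyl ester F5.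
- Enolisation with a C2-symmetric 1,2-diphenylethane-1,2-diamine bis(sulfonamide) bromoborane and Et3N (toluene–hexane, −78 °C → rt) under conditions that give the E(O)-boron enolate would give the anti pentenoic acid F6 through a chair transition state. The reagent enantiomer is chosen for the (2S,3S) isomer.
- LiAlH4 (THF, 0 °C) would reduce F6 to 9.

**Step 8.** Oxidative addition into a C–Br bond flanked on both sides may be slow, so that protodebromination and decomposition of the stannane compete. Fallback, from 10 back to 15: bromine–lithium exchange (t-BuLi, THF, −78 °C) and addition to acetaldehyde would give the benzylic carbinol F7 as a mixture of carbinol epimers. Hydroboration–oxidation of its vinyl group (9-BBN; NaOH, H2O2) would give the diol F8, and Dess–Martin periodinane in excess would oxidise both hydroxyl groups to give 15.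

**Step 12.** Hydrogen may be delivered without direction from the face away from the side chain (giving the cis isomer) if the hydroxymethyl group does not hold the metal, or the catalyst may deactivate before the hindered alkene is consumed. Fallback, from 16 back to 18: catalyst-controlled hydrogenation of the silyl ether 16 with [Ir(cod)(L)]BArF (L = 2-[2-(diphenylphosphino)phenyl]-4-tert-butyl-4,5-dihydrooxazole, the enantiomer that adds hydrogen to the Si face of C4; H2 50 bar, CH2Cl2) would give the trans tetralin bis-silyl ether F9. TBAF would then give 18.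

**Step 14.** The borates of the primary alcohols may be converted into alkyl bromides if the mixture warms, and the catechol may oxidise during work-up. Fallback, from 20 back to 21: acetylation (Ac2O, pyridine) would give the diacetate F10. BBr3 (−78 → 0 °C) would then cleave only the methyl ethers to give the catechol diacetate F11, and K2CO3 in degassed MeOH would remove the acetates to give 21.

## Further compounds

F1 | step 10 | tert-butyl{[(2S,6S)-7-[(tert-butyldimethylsilyl)oxy]-2-[(1S)-1-[3,4-dimethoxy-2-(prop-1-en-2-yl)phenyl]but-3-en-1-yl]-6-methylheptyl]oxy}dimethylsilane | C[C@H](CO[Si](C)(C)C(C)(C)C)CCC[C@H](CO[Si](C)(C)C(C)(C)C)[C@H](CC=C)c1ccc(OC)c(OC)c1C(C)=C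
F2 | step 5 | (S)-7-[(tert-butyldimethylsilyl)oxy]-6-methylheptanoic acid | C[C@H](CO[Si](C)(C)C(C)(C)C)CCCCC(=O)O
F3 | step 5 | ethyl (E)-3-(2-bromo-3,4-dimethoxyphenyl)prop-2-enoate | CCOC(=O)/C=C/c1ccc(OC)c(OC)c1Br
F4 | step 5 | (E)-3-(2-bromo-3,4-dimethoxyphenyl)prop-2-en-1-ol | OC/C=C/c1ccc(OC)c(OC)c1Br
F5 | step 5 | (E)-3-(2-bromo-3,4-dimethoxyphenyl)prop-2-en-1-yl (S)-7-[(tert-butyldimethylsilyl)oxy]-6-methylheptanoate | C[C@H](CO[Si](C)(C)C(C)(C)C)CCCCC(=O)OC/C=C/c1ccc(OC)c(OC)c1Br
F6 | step 5 | (2S,3S)-3-(2-bromo-3,4-dimethoxyphenyl)-2-[(4S)-5-[(tert-butyldimethylsilyl)oxy]-4-methylpentyl]pent-4-enoic acid | C[C@H](CO[Si](C)(C)C(C)(C)C)CCC[C@H](C(=O)O)[C@H](C=C)c1ccc(OC)c(OC)c1Br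
F7 | step 8 | 1-{6-[(3S,4S,8S)-9-[(tert-butyldimethylsilyl)oxy]-4-{[(tert-butyldimethylsilyl)oxy]methyl}-8-methylnon-1-en-3-yl]-2,3-dimethoxyphenyl}ethan-1-ol (both carbinol epimers) | C[C@H](CO[Si](C)(C)C(C)(C)C)CCC[C@H](CO[Si](C)(C)C(C)(C)C)[C@H](C=C)c1ccc(OC)c(OC)c1C(C)O
F8 | step 8 | (3S,4S,8S)-9-[(tert-butyldimethylsilyl)oxy]-4-{[(tert-butyldimethylsilyl)oxy]methyl}-3-[2-(1-hydroxyethyl)-3,4-dimethoxyphenyl]-8-methylnonan-1-ol (both carbinol epimers) | C[C@H](CO[Si](C)(C)C(C)(C)C)CCC[C@H](CO[Si](C)(C)C(C)(C)C)[C@H](CCO)c1ccc(OC)c(OC)c1C(C)O
F9 | step 12 | (1S,4R)-1-[(2S,6S)-1,7-bis[(tert-butyldimethylsilyl)oxy]-6-methylheptan-2-yl]-5,6-dimethoxy-4-methyl-1,2,3,4-tetrahydronaphthalene | C[C@H](CO[Si](C)(C)C(C)(C)C)CCC[C@H](CO[Si](C)(C)C(C)(C)C)[C@@H]1CC[C@@H](C)c2c1ccc(OC)c2OC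
F10 | step 14 | (5R,8S)-8-[(2S,6S)-1,7-diacetoxy-6-methylheptan-2-yl]-3,4-dimethoxy-5-methyl-5,6,7,8-tetrahydronaphthalene-2-carboxylic acid | C[C@H](COC(C)=O)CCC[C@H](COC(C)=O)[C@@H]1CC[C@@H](C)c2c1cc(C(=O)O)c(OC)c2OC
F11 | step 14 | (5R,8S)-8-[(2S,6S)-1,7-diacetoxy-6-methylheptan-2-yl]-3,4-dihydroxy-5-methyl-5,6,7,8-tetrahydronaphthalene-2-carboxylic acid | C[C@H](COC(C)=O)CCC[C@H](COC(C)=O)[C@@H]1CC[C@@H](C)c2c1cc(C(=O)O)c(O)c2O
A1 | alternative 1 | methyl 2,3-dihydroxybenzoate with the (E)-pent-3-en-2-yl arm on C4a and the vinyl-bearing bis-silyl side chain on C8a (target numbering) | C[C@H](CO[Si](C)(C)C(C)(C)C)CCC[C@H](CO[Si](C)(C)C(C)(C)C)[C@H](C=C)c1cc(C(=O)OC)c(O)c(O)c1[C@H](C)/C=C/C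
A2 | alternative 2 | methyl 5-formyl-6-hydroxy-4-methyltetralin-7-carboxylate with the bis-silyl side chain on C1 (target numbering) | C[C@H](CO[Si](C)(C)C(C)(C)C)CCC[C@H](CO[Si](C)(C)C(C)(C)C)[C@@H]1CC[C@@H](C)c2c1cc(C(=O)OC)c(O)c2C=O
A3 | alternative 3 | trans-5-methoxy-4-methyl-1-vinyl-1,2,3,4-tetrahydronaphthalen-6-ol (target numbering) | C=C[C@@H]1CC[C@@H](C)c2c1ccc(O)c2OC
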